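**Retrosynthetic overview**

1. The target is a 2‑aryl‑3‑hydroxymethyl‑4‑arylmethyl oxolane whose 4‑arylmethyl ring is O‑linked to a threo (αR,βR) guaiacylglycerol. The last operations are acetonide hydrolysis, then hydrogenolysis of two aryl benzyl ethers.
2. The strategy rests on the oxolane ring O1–C2–C3–C4–C5: the C3–C4 bond joins C3 (bearing CH2OH, a carbon β to oxygen) to C4 (bearing ArCH2). It is cut as a C3 radical adding to a styrene, so C3/CH2OH come from a terminal epoxide and C4/C5/O1 from an (E)‑cinnamyl ether; C2 (aryl‑bearing, on O1) is the only controlling stereocentre.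
3. Precursor 17 is the Williamson ether of epoxy alcohol 4 (vinyl Grignard on O‑benzylvanillin, then Sharpless kinetic‑resolution epoxidation) with cinnamyl bromide 16.
4. Bromide 16 comes from methyl ferulate: phenol alkylation with a bromoacetyl Evans imide, boron syn‑glycolate aldol with O‑benzylvanillin (sets αR,βR), NaBH4 removal of the auxiliary, acetonide, DIBAL‑H, Appel bromination.
5. Only one ring is built, the oxolane (step 11, 5‑exo); the 1,3‑dioxane is a protecting group put on in step 7 and removed in step 12.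

Key step: step 11

Remark on the chemistry: O‑benzylvanillin (1) and methyl ferulate (8) are taken as purchased materials (each is one step from vanillin or ferulic acid). Oxolane atoms are numbered O1, C2 (aryl), C3 (CH2OH), C4 (CH2Ar), C5; the glycerol carbons are α (benzylic), β, γ.

**Route**

Step 1
Reactants: 1 4‑(benzyloxy)‑3‑methoxybenzaldehyde; 2 vinylmagnesium bromide
Product: 3 (±)‑1‑[4‑(benzyloxy)‑3‑methoxyphenyl]prop‑2‑en‑1‑ol
Conditions: THF, 0 °C; sat. aq. NH4Cl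
Reagents that add atoms: none
Why: Grignard 1,2‑addition of a vinyl nucleophile to a non‑enolisable aryl aldehyde; the carbinol centre forms racemic and is resolved in step 2.

Step 2
Reactants: 3 (±)‑1‑[4‑(benzyloxy)‑3‑methoxyphenyl]prop‑2‑en‑1‑ol
Product: 4 (R)‑[4‑(benzyloxy)‑3‑methoxyphenyl][(2S)‑oxiran‑2‑yl]methanol (erythro epoxy alcohol)
Conditions: Ti(OiPr)4 (0.15 equiv), D‑(−)‑DIPT (0.2 equiv), t‑BuOOH (0.45 equiv), 4 Å MS, CH2Cl2, −20 °C
Reagents that add atoms: tert‑butyl hydroperoxide, CC(C)(C)OO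
Why: Sharpless asymmetric epoxidation run as a kinetic resolution: with D‑(−)‑DIPT the (S)‑alcohol is the fast enantiomer and is epoxidised anti to its aryl group, so with substoichiometric oxidant the epoxy alcohol should carry the carbinol configuration needed for C2 (labelled R here because the oxiranyl carbon outranks aryl), while unreacted (R)‑3 is removed by chromatography.

Step 3
Reactants: 5 (S)‑4‑benzyl‑2‑oxazolidinone; 6 bromoacetyl bromide
Product: 7 (4S)‑4‑benzyl‑3‑(2‑bromoacetyl)‑1,3‑oxazolidin‑2‑one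
Conditions: n‑BuLi, THF, −78 °C; then 6, −78 → 0 °C
Reagents that add atoms: none
Why: N‑acylation of the lithiated oxazolidinone by an acid bromide, which at −78 °C is much faster than displacement of the α‑bromide; no new stereocentre.

Step 4
Reactants: 7 (4S)‑4‑benzyl‑3‑(2‑bromoacetyl)‑1,3‑oxazolidin‑2‑one; 8 methyl (E)‑3‑(4‑hydroxy‑3‑methoxyphenyl)prop‑2‑enoate (methyl ferulate)
Product: 9 methyl (E)‑3‑(4‑{2‑[(4S)‑4‑benzyl‑2‑oxo‑1,3‑oxazolidin‑3‑yl]‑2‑oxoethoxy}‑3‑methoxyphenyl)prop‑2‑enoate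
Conditions: K2CO3, acetone, rt → 45 °C
Reagents that add atoms: none
Why: Williamson ether synthesis in which the phenoxide displaces the activated α‑bromo imide by SN2; the mild carbonate base should leave the imide and the methyl ester intact.

Step 5
Reactants: 9 aryloxyacetyl imide; 1 4‑(benzyloxy)‑3‑methoxybenzaldehyde
Product: 12 methyl (E)‑3‑(4‑{[(1R,2S)‑1‑[4‑(benzyloxy)‑3‑methoxyphenyl]‑3‑[(4S)‑4‑benzyl‑2‑oxo‑1,3‑oxazolidin‑3‑yl]‑1‑hydroxy‑3‑oxopropan‑2‑yl]oxy}‑3‑methoxyphenyl)prop‑2‑enoate (syn aldol adduct), via dibutylboron Z‑enolate 10 (not isolated), via dibutylboron aldolate 11 (not isolated)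
Conditions: Bu2BOTf, iPr2NEt, CH2Cl2, −78 → 0 °C; 1, −78 → 0 °C; pH 7 buffer, MeOH, 30% H2O2, 0 °C
Reagents that add atoms: none
Why: Evans boron syn‑glycolate aldol: the Z‑enolate reacts through a Zimmerman–Traxler chair on the face away from the benzyl group of the (S)‑auxiliary, setting the carbinol centre (R) and the aryloxy‑bearing centre (S in the imide, R once the carbonyl is reduced) as the syn pair, which is the threo pair of the arylglycerol.

Step 6
Reactants: 12 syn aldol adduct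
Product: 13 methyl (E)‑3‑(4‑{[(1R,2R)‑1‑[4‑(benzyloxy)‑3‑methoxyphenyl]‑1,3‑dihydroxypropan‑2‑yl]oxy}‑3‑methoxyphenyl)prop‑2‑enoate
Conditions: NaBH4, THF/H2O (4:1), 0 °C → rt
Reagents that add atoms: none
Why: Borohydride reductive cleavage of the N‑acyl oxazolidinone at its activated exocyclic carbonyl gives the primary alcohol and returns the auxiliary; NaBH4 in wet THF should not touch the conjugated methyl ester, and no stereocentre is involved.

Step 7
Reactants: 13 threo diol ester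
Product: 14 methyl (E)‑3‑(4‑{[(4R,5R)‑4‑[4‑(benzyloxy)‑3‑methoxyphenyl]‑2,2‑dimethyl‑1,3‑dioxan‑5‑yl]oxy}‑3‑methoxyphenyl)prop‑2‑enoate (cis‑4,5‑dioxane)
Conditions: 2,2‑dimethoxypropane, PPTS (cat.), CH2Cl2, rt
Reagents that add atoms: 2,2‑dimethoxypropane, COC(C)(C)OC
Why: Acid‑catalysed transketalisation closes the six‑membered acetonide over the α,γ‑diol without breaking a C–O bond at either stereocentre, so the threo pair is kept as the cis‑4‑aryl‑5‑aryloxy dioxane.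

Step 8
Reactants: 14 acetonide ester
Product: 15 (E)‑3‑(4‑{[(4R,5R)‑4‑[4‑(benzyloxy)‑3‑methoxyphenyl]‑2,2‑dimethyl‑1,3‑dioxan‑5‑yl]oxy}‑3‑methoxyphenyl)prop‑2‑en‑1‑ol
Conditions: DIBAL‑H (2.5 equiv), CH2Cl2, −78 °C; Rochelle salt
Reagents that add atoms: none
Why: DIBAL‑H 1,2‑reduction of an α,β‑unsaturated ester to the (E)‑allylic alcohol at low temperature; acetonide and benzyl ether are inert.

Step 9
Reactants: 15 cinnamyl alcohol
Product: 16 (4R,5R)‑4‑[4‑(benzyloxy)‑3‑methoxyphenyl]‑5‑{4‑[(E)‑3‑bromoprop‑1‑enyl]‑2‑methoxyphenoxy}‑2,2‑dimethyl‑1,3‑dioxane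
Conditions: CBr4, PPh3, 2,6‑lutidine (cat.), CH2Cl2, 0 °C; used crude at once
Reagents that add atoms: carbon tetrabromide, BrC(Br)(Br)Br
Why: Appel bromination converts the primary allylic alcohol into the bromide under near‑neutral conditions that spare the acetonide; the electron‑rich cinnamyl bromide is not stored.

Step 10
Reactants: 4 erythro epoxy alcohol; 16 cinnamyl bromide
Product: 17 (4R,5R)‑4‑[4‑(benzyloxy)‑3‑methoxyphenyl]‑5‑{4‑[(E)‑3‑{(R)‑[4‑(benzyloxy)‑3‑methoxyphenyl][(2S)‑oxiran‑2‑yl]methoxy}prop‑1‑enyl]‑2‑methoxyphenoxy}‑2,2‑dimethyl‑1,3‑dioxane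
Conditions: NaH added to 4 + 16, n‑Bu4NI (cat.), THF/DMF (4:1), 0 °C → rt
Reagents that add atoms: none
Why: Williamson etherification of a secondary alkoxide with a primary allylic bromide (SN2); in an aprotic medium with the bromide already present, alkylation should outrun Payne migration of the epoxide, and the carbinol C–O bond is not broken so its configuration is retained.

Step 11
Reactants: 17 epoxy cinnamyl ether
Product: 20 [(2S,3R,4R)‑2‑[4‑(benzyloxy)‑3‑methoxyphenyl]‑4‑(4‑{[(4R,5R)‑4‑[4‑(benzyloxy)‑3‑methoxyphenyl]‑2,2‑dimethyl‑1,3‑dioxan‑5‑yl]oxy}‑3‑methoxybenzyl)oxolan‑3‑yl]methanol, via β‑titanoxy radical 18 (not isolated), via benzyltitanium alkoxide 19 (not isolated)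
Conditions: Cp2TiCl2 (2.5 equiv), Zn dust, THF, rt (green Cp2TiCl); added dropwise to 17 in THF (ca. 0.02 M), rt; sat. aq. NaH2PO4
Reagents that add atoms: none
Why: Cp2TiCl transfers one electron to the terminal epoxide, which opens to the secondary β‑titanoxy radical 18 and so erases the oxirane stereocentre; 18 adds to the near carbon of the (E)‑styrenyl double bond, forming C3–C4 and closing the oxolane ring O1–C2–C3–C4–C5 in a 5‑exo‑trig mode, and the benzylic radical is reduced by a second Cp2TiCl to the benzyltitanium species 19, which is protonated on work‑up to the ArCH2 group. The closest known reaction type is the titanocene(III) reductive epoxide opening with 5‑exo radical cyclisation of 1‑aryl‑2,3‑epoxypropyl cinnamyl ethers to 2‑aryl‑3‑hydroxymethyl‑4‑benzyl oxolanes. In the chair‑like transition state the only pre‑set centre, C2 (R in 17, S in 20 by a change of CIP priorities only), holds its aryl group pseudo‑equatorial, so the CH2OTi branch on C3 goes trans to it (3R) and the 1,5‑cis preference of a 1‑substituted hexenyl‑type radical puts the arylmethyl group on C4 cis to that branch (4R). The step needs opening to the secondary and not the primary radical, which the preference of Ti(III) for the more substituted radical secures. It needs ring closure faster than capture of 18 by titanium(III), secured by the fast addition to a styrene and by slow addition of the reagent at high dilution. It needs 2,3‑trans/3,4‑cis selection, secured by the C2 aryl group; acetonide, benzyl ethers and aryl ethers are inert to Cp2TiCl.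

Step 12
Reactants: 20 protected oxolane
Product: 21 (1R,2R)‑1‑[4‑(benzyloxy)‑3‑methoxyphenyl]‑2‑(4‑{[(3R,4R,5S)‑5‑[4‑(benzyloxy)‑3‑methoxyphenyl]‑4‑(hydroxymethyl)oxolan‑3‑yl]methyl}‑2‑methoxyphenoxy)propane‑1,3‑diol
Conditions: AcOH/THF/H2O (3:1:1), 40 °C
Reagents that add atoms: none
Why: Mild acid hydrolysis of the isopropylidene acetal cleaves at the acetal carbon, so the α and β centres keep their configuration, and with the phenols still benzylated the benzylic C2–O1 and Cα–O bonds should not ionise.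

Step 13
Reactants: 21 bis‑benzyl ether
Product: 22 (1R,2R)‑1‑(4‑hydroxy‑3‑methoxyphenyl)‑2‑(4‑{[(3R,4R,5S)‑5‑(4‑hydroxy‑3‑methoxyphenyl)‑4‑(hydroxymethyl)oxolan‑3‑yl]methyl}‑2‑methoxyphenoxy)propane‑1,3‑diol (target)
Conditions: H2 (1 atm), 10% Pd/C, EtOAc/EtOH, rt; stopped on consumption of 21
Reagents that add atoms: none
Why: Catalytic hydrogenolysis of the two aryl benzyl ethers under neutral conditions; the O–CH2Ph bonds should cleave well before the benzylic C2–O1 and Cα–OH bonds, and no stereocentre is touched.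

**Compound list**

1 | 4‑(benzyloxy)‑3‑methoxybenzaldehyde (O‑benzylvanillin) | COc1cc(C=O)ccc1OCc1ccccc1 | starting material
2 | vinylmagnesium bromide | C=C[Mg]Br | starting material
3 | (±)‑1‑[4‑(benzyloxy)‑3‑methoxyphenyl]prop‑2‑en‑1‑ol | C=CC(O)c1ccc(OCc2ccccc2)c(OC)c1 | intermediate
4 | (R)‑[4‑(benzyloxy)‑3‑methoxyphenyl][(2S)‑oxiran‑2‑yl]methanol | O[C@H](c1ccc(OCc2ccccc2)c(OC)c1)[C@@H]1CO1 | intermediate
5 | (S)‑4‑benzyl‑2‑oxazolidinone | O=C1N[C@@H](Cc2ccccc2)CO1 | starting material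
6 | bromoacetyl bromide | BrCC(Br)=O | starting material
7 | (4S)‑4‑benzyl‑3‑(2‑bromoacetyl)‑1,3‑oxazolidin‑2‑one | O=C(CBr)N1C(=O)OC[C@@H]1Cc1ccccc1 | intermediate
8 | methyl (E)‑3‑(4‑hydroxy‑3‑methoxyphenyl)prop‑2‑enoate (methyl ferulate) | COC(=O)/C=C/c1ccc(O)c(OC)c1 | starting material
9 | methyl (E)‑3‑(4‑{2‑[(4S)‑4‑benzyl‑2‑oxo‑1,3‑oxazolidin‑3‑yl]‑2‑oxoethoxy}‑3‑methoxyphenyl)prop‑2‑enoate | COC(=O)/C=C/c1ccc(OCC(=O)N2C(=O)OC[C@@H]2Cc2ccccc2)c(OC)c1 | intermediate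
10 | dibutylboron (Z)‑enolate of 9 | CCCCB(CCCC)O/C(=C\Oc1ccc(/C=C/C(=O)OC)cc1OC)N1C(=O)OC[C@@H]1Cc1ccccc1 | intermediate (not isolated)
11 | dibutylboron aldolate of 12 | COc1cc([C@@H](OB(CCCC)CCCC)[C@@H](C(=O)N2C(=O)OC[C@@H]2Cc2ccccc2)Oc2ccc(/C=C/C(=O)OC)cc2OC)ccc1OCc1ccccc1 | intermediate (not isolated)
12 | syn aldol adduct, (1R,2S) in the propan‑2‑yl numbering, on the (4S)‑auxiliary | COc1cc([C@@H](O)[C@@H](C(=O)N2C(=O)OC[C@@H]2Cc2ccccc2)Oc2ccc(/C=C/C(=O)OC)cc2OC)ccc1OCc1ccccc1 | intermediate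
13 | methyl (E)‑3‑(4‑{[(1R,2R)‑1‑[4‑(benzyloxy)‑3‑methoxyphenyl]‑1,3‑dihydroxypropan‑2‑yl]oxy}‑3‑methoxyphenyl)prop‑2‑enoate | COc1cc([C@@H](O)[C@@H](CO)Oc2ccc(/C=C/C(=O)OC)cc2OC)ccc1OCc1ccccc1 | intermediate
14 | methyl (E)‑3‑(4‑{[(4R,5R)‑4‑[4‑(benzyloxy)‑3‑methoxyphenyl]‑2,2‑dimethyl‑1,3‑dioxan‑5‑yl]oxy}‑3‑methoxyphenyl)prop‑2‑enoate | COc1cc([C@@H](OC(C)(C)OC3)[C@@H]3Oc2ccc(/C=C/C(=O)OC)cc2OC)ccc1OCc1ccccc1 | intermediate
15 | (E)‑3‑(4‑{[(4R,5R)‑4‑[4‑(benzyloxy)‑3‑methoxyphenyl]‑2,2‑dimethyl‑1,3‑dioxan‑5‑yl]oxy}‑3‑methoxyphenyl)prop‑2‑en‑1‑ol | COc1cc([C@@H](OC(C)(C)OC3)[C@@H]3Oc2ccc(/C=C/CO)cc2OC)ccc1OCc1ccccc1 | intermediate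
16 | (4R,5R)‑4‑[4‑(benzyloxy)‑3‑methoxyphenyl]‑5‑{4‑[(E)‑3‑bromoprop‑1‑enyl]‑2‑methoxyphenoxy}‑2,2‑dimethyl‑1,3‑dioxane | COc1cc([C@@H](OC(C)(C)OC3)[C@@H]3Oc2ccc(/C=C/CBr)cc2OC)ccc1OCc1ccccc1 | intermediate
17 | (4R,5R)‑4‑[4‑(benzyloxy)‑3‑methoxyphenyl]‑5‑{4‑[(E)‑3‑{(R)‑[4‑(benzyloxy)‑3‑methoxyphenyl][(2S)‑oxiran‑2‑yl]methoxy}prop‑1‑enyl]‑2‑methoxyphenoxy}‑2,2‑dimethyl‑1,3‑dioxane (key‑step precursor) | COc1cc([C@@H](OC(C)(C)OC3)[C@@H]3Oc2ccc(/C=C/CO[C@H](c4ccc(OCc5ccccc5)c(OC)c4)[C@@H]6CO6)cc2OC)ccc1OCc1ccccc1 | intermediate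
18 | β‑titanoxy secondary radical from 17 (Cp drawn σ‑bound) | COc1cc([C@@H](OC(C)(C)OC3)[C@@H]3Oc2ccc(/C=C/CO[C@H](c4ccc(OCc5ccccc5)c(OC)c4)[CH]CO[Ti](Cl)(C6C=CC=C6)C6C=CC=C6)cc2OC)ccc1OCc1ccccc1 | intermediate (not isolated)
19 | cyclised benzyltitanium(IV) titanium alkoxide (Cp drawn σ‑bound) | COc1cc([C@@H](OC(C)(C)OC3)[C@@H]3Oc2ccc(C([C@H]4CO[C@H](c5ccc(OCc6ccccc6)c(OC)c5)[C@H]4CO[Ti](Cl)(C7C=CC=C7)C7C=CC=C7)[Ti](Cl)(C8C=CC=C8)C8C=CC=C8)cc2OC)ccc1OCc1ccccc1 | intermediate (not isolated)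
20 | [(2S,3R,4R)‑2‑[4‑(benzyloxy)‑3‑methoxyphenyl]‑4‑(4‑{[(4R,5R)‑4‑[4‑(benzyloxy)‑3‑methoxyphenyl]‑2,2‑dimethyl‑1,3‑dioxan‑5‑yl]oxy}‑3‑methoxybenzyl)oxolan‑3‑yl]methanol (key‑step product) | COc1cc([C@@H](OC(C)(C)OC3)[C@@H]3Oc2ccc(C[C@H]4CO[C@H](c5ccc(OCc6ccccc6)c(OC)c5)[C@H]4CO)cc2OC)ccc1OCc1ccccc1 | intermediate
21 | (1R,2R)‑1‑[4‑(benzyloxy)‑3‑methoxyphenyl]‑2‑(4‑{[(3R,4R,5S)‑5‑[4‑(benzyloxy)‑3‑methoxyphenyl]‑4‑(hydroxymethyl)oxolan‑3‑yl]methyl}‑2‑methoxyphenoxy)propane‑1,3‑diol | COc1cc([C@@H](O)[C@@H](CO)Oc2ccc(C[C@H]3CO[C@H](c4ccc(OCc5ccccc5)c(OC)c4)[C@H]3CO)cc2OC)ccc1OCc1ccccc1 | intermediate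
22 | (1R,2R)‑1‑(4‑hydroxy‑3‑methoxyphenyl)‑2‑(4‑{[(3R,4R,5S)‑5‑(4‑hydroxy‑3‑methoxyphenyl)‑4‑(hydroxymethyl)oxolan‑3‑yl]methyl}‑2‑methoxyphenoxy)propane‑1,3‑diol | COc1cc([C@@H](O)[C@@H](CO)Oc2ccc(C[C@H]3CO[C@H](c4ccc(O)c(OC)c4)[C@H]3CO)cc2OC)ccc1O | target

**Step count**

Total: 13 steps. Longest linear sequence: 11 steps (steps 3–9, then 10–13, from (S)‑4‑benzyl‑2‑oxazolidinone).

**Steps most likely to fail, with fallbacks**

Step 11. Radical 18 may be captured by titanium(III) before it closes the ring, which leads by β‑elimination to an allyl ether, and the ring‑closing transition state may not discriminate well enough between the cis and trans arrangement at C3/C4. The fallback forms the same C3 radical by a tin‑hydride chain in which no metal reductant is present. It sets out from 17. The terminal epoxide is opened at its CH2 terminus by hydroxide (NaOH, DMSO/H2O, 80 °C) to the (2S,3R)‑1,2‑diol of 17 F1. Thiocarbonyldiimidazole in warm toluene converts this into the cyclic thionocarbonate (1,3‑dioxolane‑2‑thione) F2. Slow addition of Bu3SnH/AIBN in refluxing benzene should fragment F2 toward the secondary radical (Barton–McCombie type), which cyclises 5‑exo and takes hydrogen from the stannane to give the cyclised O‑alkyl S‑tributylstannyl thiocarbonate F3. K2CO3 in aqueous methanol cleaves F3, and the route is rejoined at 20.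

Step 10. The electron‑rich cinnamyl bromide may ionise and be lost to hydrolysis or self‑alkylation before the alkoxide captures it, and the epoxide may migrate (Payne) in the alkoxide of 4. The fallback avoids the bromide and the strongly basic alkoxide. It sets out from 15, which is acetylated (Ac2O, pyridine) to the (E)‑cinnamyl acetate F4. Palladium‑catalysed allylic etherification (Tsuji–Trost type: Pd(OAc)2, a biaryl di‑tert‑butylphosphine, Et2Zn 0.5 equiv to deprotonate 4, THF, rt) should join F4 and 4 at the unsubstituted allyl terminus, and the route is rejoined at 17.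

Step 2. The epoxy alcohol is the product of a kinetic resolution, so its enantiomeric purity is capped by the rate ratio of the two enantiomers of 3 and erodes as conversion rises; a monosubstituted vinyl group is also epoxidised slowly. The fallback takes the stereocentre from a recovered substrate, whose purity rises with conversion. It sets out from 3. Lipase‑catalysed acylation (Burkholderia cepacia lipase or CAL‑B, vinyl acetate, MTBE, rt) should convert the (R)‑enantiomer into (R)‑1‑[4‑(benzyloxy)‑3‑methoxyphenyl]prop‑2‑enyl acetate F6 and leave (S)‑1‑[4‑(benzyloxy)‑3‑methoxyphenyl]prop‑2‑en‑1‑ol F5. F5 is then epoxidised to full conversion under the matched Sharpless conditions (D‑(−)‑DIPT, Ti(OiPr)4, t‑BuOOH, −20 °C), and the route is rejoined at 4.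

**Further compounds**

F1 | step 11 | (2S,3R)‑3‑[4‑(benzyloxy)‑3‑methoxyphenyl]‑3‑{[(E)‑3‑(4‑{[(4R,5R)‑4‑[4‑(benzyloxy)‑3‑methoxyphenyl]‑2,2‑dimethyl‑1,3‑dioxan‑5‑yl]oxy}‑3‑methoxyphenyl)prop‑2‑enyl]oxy}propane‑1,2‑diol | COc1cc([C@@H](OC(C)(C)OC3)[C@@H]3Oc2ccc(/C=C/CO[C@H](c4ccc(OCc5ccccc5)c(OC)c4)[C@@H](O)CO)cc2OC)ccc1OCc1ccccc1
F2 | step 11 | cyclic thionocarbonate (1,3‑dioxolane‑2‑thione) of F1 | COc1cc([C@@H](OC(C)(C)OC3)[C@@H]3Oc2ccc(/C=C/CO[C@H](c4ccc(OCc5ccccc5)c(OC)c4)[C@@H]6COC(=S)O6)cc2OC)ccc1OCc1ccccc1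
F3 | step 11 | O‑alkyl S‑tributylstannyl thiocarbonate of 20 | COc1cc([C@@H](OC(C)(C)OC3)[C@@H]3Oc2ccc(C[C@H]4CO[C@H](c5ccc(OCc6ccccc6)c(OC)c5)[C@H]4COC(=O)S[Sn](CCCC)(CCCC)CCCC)cc2OC)ccc1OCc1ccccc1
F4 | step 10 | (E)‑cinnamyl acetate of 15 | COc1cc([C@@H](OC(C)(C)OC3)[C@@H]3Oc2ccc(/C=C/COC(C)=O)cc2OC)ccc1OCc1ccccc1
F5 | step 2 | (S)‑1‑[4‑(benzyloxy)‑3‑methoxyphenyl]prop‑2‑en‑1‑ol | O[C@H](c1ccc(OCc2ccccc2)c(OC)c1)C=C
F6 | step 2 | (R)‑1‑[4‑(benzyloxy)‑3‑methoxyphenyl]prop‑2‑enyl acetate | CC(=O)O[C@@H](c1ccc(OCc2ccccc2)c(OC)c1)C=C
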